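**Plan**

- Feature: ring A is a 1,3,5-trioxygenated benzene in which C4a carries the C4 ketone and C8a carries O1 (flavanone numbering), so its C4a=C8a edge is the enol-ether C=C of a 2-aryl-2,3-dihydro-4H-pyran-4-one.
- Cuts: the four ring A bonds C8–C8a, C7–C8, C5–C6 and C4a–C5 are cut first, giving a 6-(diazoacetyl)dihydropyranone and (triisopropylsilyloxy)acetylene. Ring C is then cut at O1–C8a and C4a–C8a, the chain at C2–C3, and ring B at aryl–CHO and aryl–geranyl.
- Forward order: ring B is dressed (MOM ethers, geranyl, CHO), C2 is set, the chain is extended to a 2,4-diketo ester, ring C closes, the diazoketone is made, and ring A is annulated last. Two deprotections finish the synthesis.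
- Stereochemistry: the only stereocentre, C2 (S), comes from a reagent-controlled Brown allylboration and is kept away from strong base afterwards. The E alkene of the side chain comes with geranyl bromide.

Key step: step 12

Assumption: lithium acetylide is taken to be oxidised by t-BuOOLi to lithium ethynolate below the temperature at which it disproportionates, as substituted lithium acetylides are, and the parent ynolate is taken to silylate on oxygen with i-Pr3SiOTf.

Abbreviation: Ar = 5-[(2E)-3,7-dimethylocta-2,6-dien-1-yl]-2,4-bis(methoxymethoxy)phenyl (ring B with the geranyl chain at C5′ and MOM ethers on O2′ and O4′).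

**Route**

Step 1
Reactants: 1 4,6-dibromoresorcinol
Product: 2 1,5-dibromo-2,4-bis(methoxymethoxy)benzene
Conditions: MeOCH2Cl, i-Pr2NEt, CH2Cl2, 0 °C → rt
Reagents that add atoms: chloromethyl methyl ether, COCCl
Why: Base-mediated O-alkylation (Williamson-type acetal formation) of both phenols should proceed cleanly because the bromine-flanked hydroxyls are acidic and open to the small chloromethyl ether, and the MOM ethers then survive every organometallic and basic step that follows.

Step 2
Reactants: 2 1,5-dibromo-2,4-bis(methoxymethoxy)benzene; 3 geranyl bromide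
Product: 5 1-bromo-5-[(2E)-3,7-dimethylocta-2,6-dien-1-yl]-2,4-bis(methoxymethoxy)benzene (ArBr), via aryllithium 4 (not isolated)
Conditions: n-BuLi (1.0 equiv), THF, −78 °C; CuBr·SMe2 (10 mol%), 3, −78 → 0 °C
Reagents that add atoms: none
Why: Bromine–lithium exchange stops at the monolithio stage because the first aryllithium deactivates the ring toward a second exchange, and copper-catalysed SN2 allylation with the primary allylic bromide should join the chain at its CH2 terminus with the E alkene intact.

Step 3
Reactants: 5 ArBr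
Product: 7 5-geranyl-2,4-bis(methoxymethoxy)benzaldehyde (ArCHO), via aryllithium 6 (not isolated)
Conditions: n-BuLi, THF, −78 °C; DMF, −78 → 0 °C; H2O
Reagents that add atoms: N,N-dimethylformamide, CN(C)C=O
Why: A second bromine–lithium exchange gives an aryllithium chelated by the neighbouring MOM ether, and Bouveault formylation with DMF delivers the aldehyde after collapse of the hemiaminal on aqueous quench.

Step 4
Reactants: 7 ArCHO
Product: 9 (1S)-1-Ar-but-3-en-1-ol, via borinate 8 (not isolated)
Conditions: (−)-Ipc2B(allyl), Et2O, −78 °C; NaOH, H2O2, 0 °C → rt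
Reagents that add atoms: (−)-B-allyldiisopinocampheylborane, C=CCB([C@H]1[C@H](C)[C@H]2C[C@@H](C1)C2(C)C)[C@H]1[C@H](C)[C@H]2C[C@@H](C1)C2(C)C
Why: Brown asymmetric allylboration through a chair Zimmerman–Traxler transition state, with the isopinocampheyl groups of the (+)-α-pinene-derived reagent directing allyl to the Si face of the aldehyde, should set the future C2 as S, the sense this reagent shows with aromatic aldehydes.

Step 5
Reactants: 9 (1S)-1-Ar-but-3-en-1-ol
Product: 10 tert-butyl{[(1S)-1-Ar-but-3-en-1-yl]oxy}dimethylsilane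
Conditions: t-BuMe2SiCl, imidazole, DMF, rt
Reagents that add atoms: tert-butyldimethylsilyl chloride, CC(C)(C)[Si](C)(C)Cl
Why: Silylation of the secondary alcohol under imidazole catalysis (silyl ether protection) blocks retro-aldol and O-acylation pathways in the enolate chemistry of step 7 and is stable to the oxidation of step 6.

Step 6
Reactants: 10 silyl ether of 9
Product: 11 (4S)-4-Ar-4-(tert-butyldimethylsilyloxy)butan-2-one
Conditions: PdCl2 (10 mol%), CuCl, O2 (1 atm), DMF/H2O (7:1), rt
Reagents that add atoms: water, O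
Why: Tsuji–Wacker oxidation by divalent palladium, reoxidised by CuCl and O2, hydrates only the monosubstituted alkene in the Markovnikov sense, the trisubstituted geranyl alkenes being too hindered to bind palladium, and gives the methyl ketone without touching C2.

Step 7
Reactants: 11 methyl ketone; 12 diallyl oxalate
Product: 14 allyl (6S)-6-Ar-6-(tert-butyldimethylsilyloxy)-2,4-dioxohexanoate (largely enolised), via lithium enolate 13 (not isolated)
Conditions: LiN(SiMe3)2, THF, −78 °C; 12, −78 → 0 °C; AcOH
Reagents that add atoms: none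
Why: Kinetic deprotonation at −78 °C takes the less hindered methyl protons, and crossed Claisen condensation with the non-enolisable oxalate diester is driven to the 2,4-diketo ester by deprotonation of the acidic product, the β-silyloxy group being safe because the enolate does not form on its side.

Step 8
Reactants: 14 diketo ester
Product: 16 allyl (2S)-2-Ar-4-oxo-3,4-dihydro-2H-pyran-6-carboxylate, via lactol 15 (not isolated)
Conditions: HF·pyridine, pyridine, THF, 0 °C → rt; then camphorsulfonic acid (10 mol%), 4 Å MS, CH2Cl2, rt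
Reagents that add atoms: none
Why: Fluoride removes the silyl group, the freed hydroxyl adds to the strongly electrophilic α-keto ester carbonyl to close ring C as the six-membered lactol (6-exo-trig), and catalytic acid dehydrates this β-hydroxy ketone through its enol to the vinylogous ester (cyclodehydration of a δ-hydroxy 1,3-dicarbonyl), the C2–O bond never being broken so that the S configuration is kept.

Step 9
Reactants: 16 allyl ester
Product: 17 (2S)-2-Ar-4-oxo-3,4-dihydro-2H-pyran-6-carboxylic acid
Conditions: Pd(PPh3)4 (5 mol%), PhNHMe, THF, rt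
Reagents that add atoms: none
Why: Tsuji–Trost deallylation, in which zerovalent palladium ionises the allyl ester to a π-allyl complex that the weakly basic aniline captures, frees the acid without hydroxide, so the base-labile C3–H/C2–O1 array of the dihydropyranone is not exposed to retro-oxa-Michael opening.

Step 10
Reactants: 17 carboxylic acid
Product: 19 (2S)-6-(diazoacetyl)-2-Ar-2,3-dihydro-4H-pyran-4-one, via mixed anhydride 18 (not isolated)
Conditions: i-BuOCOCl, N-methylmorpholine, THF, −20 °C; CH2N2, Et2O, −20 → 0 °C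
Reagents that add atoms: diazomethane, C=[N+]=[N-]
Why: Acylation of diazomethane by the mixed carbonic anhydride at its more electrophilic acyl carbon (first stage of the Arndt–Eistert sequence) should give the diazoketone under neutral conditions, the donor-substituted, trisubstituted C5=C6 bond being expected to be a poor dipolarophile at −20 to 0 °C.

Step 11
Reactants: 20 acetylene
Product: 23 (triisopropylsilyloxy)acetylene, via lithium acetylide 21 (not isolated), via lithium ethynolate 22 (not isolated)
Conditions: n-BuLi, THF, −78 °C; t-BuOOLi (from t-BuOOH and LiN(SiMe3)2), −78 → −30 °C; i-Pr3SiOTf, −78 → 0 °C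
Reagents that add atoms: tert-butyl hydroperoxide, CC(C)(C)OO; triisopropylsilyl triflate, CC(C)[Si](C(C)C)(C(C)C)OS(=O)(=O)C(F)(F)F
Why: Oxidation of the lithium acetylide by lithium tert-butyl peroxide inserts oxygen into the C–Li bond to give the ynolate (acetylide-to-ynolate oxidation), and the bulky silyl triflate should then react at oxygen and not at carbon to give the silyl ynol ether.

Step 12
Reactants: 19 diazoketone; 23 (triisopropylsilyloxy)acetylene
Product: 28 (2S)-2-Ar-5-hydroxy-7-(triisopropylsilyloxy)-2,3-dihydro-4H-chromen-4-one, via vinylketene 24 (not isolated), via cyclobutenone 25 (not isolated), via dienylketene 26 (not isolated), via cyclohexadienone 27 (not isolated)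
Conditions: 23 (3 equiv), hν (365–405 nm LED), degassed ClCH2CH2Cl, rt; then 80 °C
Reagents that add atoms: none
Why: Proposed new method: light expels N2 from 19 and C8a migrates to the diazo carbon (Wolff rearrangement) to give vinylketene 24, whose electrophilic carbonyl carbon is attacked by the CH terminus of the ynol ether in a [2+2] cycloaddition to cyclobutenone 25; reversible 4π electrocyclic opening (under the light or at 80 °C) gives dienylketene 26, which closes ring A by thermal disrotatory 6π electrocyclisation between the ketene carbon (C5) and C4a, and enolisation of the β-diketone-like 27 gives the C5 phenol. The closest known reaction is the Danheiser benzannulation of α,β-unsaturated and heteroaryl diazomethyl ketones with siloxyalkynes; what is new is that the vinyl partner is the push–pull enol-ether C=C of a dihydropyranone that carries an acyl group (C4) at the closing terminus. Ring A is the only ring formed, by 6π electrocyclisation followed by tautomerisation, and no stereocentre is created: C2 is remote and the medium is neutral, so C3 is never deprotonated and ring C cannot open. Regiochemistry (silyloxy at C7, hydroxyl at C5) follows from the polarity of the ynol ether, whose nucleophilic CH carbon bonds to the ketene carbonyl. Because O1 and C4 are held cis across the endocyclic C4a=C8a bond, the ketene chain is trans to the C4 carbonyl, so oxa-6π closure to a 2-pyranone is geometrically excluded and C4a is the only terminus within reach. Chemoselectivity over enone–alkyne [2+2] photocycloaddition is sought by irradiating in the long-wavelength diazoketone band, and the hydrogen-bonded C5 hydroxyl of 28 should resist acylation by residual ketene.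

Step 13
Reactants: 28 benzannulation product
Product: 30 (2S)-2-(5-geranyl-2,4-dihydroxyphenyl)-5-hydroxy-7-(triisopropylsilyloxy)-2,3-dihydro-4H-chromen-4-one, via tris(trimethylsilyl) ether 29 (not isolated)
Conditions: Me3SiOTf, 2,2'-bipyridyl, MeCN, 0 °C → rt; then H2O
Reagents that add atoms: none
Why: Silyl triflate–bipyridyl dealkylation of aromatic MOM ethers exchanges each acetal for an aryl trimethylsilyl ether in a buffered, non-protic medium, so that the geranyl alkenes and the benzylic C2–O1 bond should not ionise and no free 4′-phenol is present to add to the chain, and water then hydrolyses the labile trimethylsilyl ethers while the bulky silyl ether at O7 stays.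

Step 14
Reactants: 30 7-O-silyl kuwanon E
Product: 31 kuwanon E
Conditions: Bu4NF, AcOH, THF, 0 °C
Reagents that add atoms: none
Why: Fluoride-induced Si–O cleavage of the aryl silyl ether, buffered with acetic acid so that the C7 phenoxide is protonated at once and ring C is not opened by retro-oxa-Michael reaction, should give kuwanon E with C2 untouched.

**Compound list**

1 | 4,6-dibromoresorcinol (4,6-dibromobenzene-1,3-diol) | Oc1cc(O)c(Br)cc1Br | starting material
2 | 1,5-dibromo-2,4-bis(methoxymethoxy)benzene | COCOc1cc(OCOC)c(Br)cc1Br | intermediate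
3 | geranyl bromide [(2E)-1-bromo-3,7-dimethylocta-2,6-diene] | CC(C)=CCC/C(C)=C/CBr | starting material
4 | 5-bromo-2,4-bis(methoxymethoxy)phenyllithium | [Li]c1cc(Br)c(OCOC)cc1OCOC | intermediate
5 | 1-bromo-5-[(2E)-3,7-dimethylocta-2,6-dien-1-yl]-2,4-bis(methoxymethoxy)benzene (ArBr) | CC(C)=CCC/C(C)=C/Cc1cc(Br)c(OCOC)cc1OCOC | intermediate
6 | 5-geranyl-2,4-bis(methoxymethoxy)phenyllithium (ArLi) | CC(C)=CCC/C(C)=C/Cc1cc([Li])c(OCOC)cc1OCOC | intermediate
7 | 5-geranyl-2,4-bis(methoxymethoxy)benzaldehyde (ArCHO) | CC(C)=CCC/C(C)=C/Cc1cc(C=O)c(OCOC)cc1OCOC | intermediate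
8 | (1S)-1-Ar-but-3-en-1-yl diisopinocampheylborinate | CC(C)=CCC/C(C)=C/Cc1cc([C@@H](OB([C@H]2[C@H](C)[C@H]3C[C@@H](C2)C3(C)C)[C@H]2[C@H](C)[C@H]3C[C@@H](C2)C3(C)C)CC=C)c(OCOC)cc1OCOC | intermediate
9 | (1S)-1-Ar-but-3-en-1-ol | CC(C)=CCC/C(C)=C/Cc1cc([C@@H](O)CC=C)c(OCOC)cc1OCOC | intermediate
10 | tert-butyl{[(1S)-1-Ar-but-3-en-1-yl]oxy}dimethylsilane | CC(C)=CCC/C(C)=C/Cc1cc([C@@H](O[Si](C)(C)C(C)(C)C)CC=C)c(OCOC)cc1OCOC | intermediate
11 | (4S)-4-Ar-4-(tert-butyldimethylsilyloxy)butan-2-one | CC(C)=CCC/C(C)=C/Cc1cc([C@@H](O[Si](C)(C)C(C)(C)C)CC(C)=O)c(OCOC)cc1OCOC | intermediate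
12 | diallyl oxalate | C=CCOC(=O)C(=O)OCC=C | starting material
13 | lithium (4S)-4-Ar-4-(tert-butyldimethylsilyloxy)but-1-en-2-olate | CC(C)=CCC/C(C)=C/Cc1cc([C@@H](O[Si](C)(C)C(C)(C)C)CC(=C)O[Li])c(OCOC)cc1OCOC | intermediate
14 | allyl (6S)-6-Ar-6-(tert-butyldimethylsilyloxy)-2,4-dioxohexanoate (drawn as the diketo tautomer) | CC(C)=CCC/C(C)=C/Cc1cc([C@@H](O[Si](C)(C)C(C)(C)C)CC(=O)CC(=O)C(=O)OCC=C)c(OCOC)cc1OCOC | intermediate
15 | allyl (6S)-6-Ar-2-hydroxy-4-oxotetrahydro-2H-pyran-2-carboxylate (lactol, C2 epimers) | CC(C)=CCC/C(C)=C/Cc1cc([C@@H]2CC(=O)CC(O)(C(=O)OCC=C)O2)c(OCOC)cc1OCOC | intermediate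
16 | allyl (2S)-2-Ar-4-oxo-3,4-dihydro-2H-pyran-6-carboxylate | CC(C)=CCC/C(C)=C/Cc1cc([C@@H]2CC(=O)C=C(C(=O)OCC=C)O2)c(OCOC)cc1OCOC | intermediate
17 | (2S)-2-Ar-4-oxo-3,4-dihydro-2H-pyran-6-carboxylic acid | CC(C)=CCC/C(C)=C/Cc1cc([C@@H]2CC(=O)C=C(C(=O)O)O2)c(OCOC)cc1OCOC | intermediate
18 | (2S)-2-Ar-4-oxo-3,4-dihydro-2H-pyran-6-carboxylic isobutyl carbonic anhydride | CC(C)=CCC/C(C)=C/Cc1cc([C@@H]2CC(=O)C=C(C(=O)OC(=O)OCC(C)C)O2)c(OCOC)cc1OCOC | intermediate
19 | (2S)-6-(diazoacetyl)-2-Ar-2,3-dihydro-4H-pyran-4-one | CC(C)=CCC/C(C)=C/Cc1cc([C@@H]2CC(=O)C=C(C(=O)C=[N+]=[N-])O2)c(OCOC)cc1OCOC | intermediate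
20 | acetylene | C#C | starting material
21 | lithium acetylide | [Li]C#C | intermediate
22 | lithium ethynolate | [Li]OC#C | intermediate
23 | (triisopropylsilyloxy)acetylene | C#CO[Si](C(C)C)(C(C)C)C(C)C | intermediate
24 | (2S)-2-Ar-6-(2-oxoethenyl)-2,3-dihydro-4H-pyran-4-one (vinylketene) | CC(C)=CCC/C(C)=C/Cc1cc([C@@H]2CC(=O)C=C(C=C=O)O2)c(OCOC)cc1OCOC | intermediate
25 | 4-[(2S)-2-Ar-4-oxo-3,4-dihydro-2H-pyran-6-yl]-3-(triisopropylsilyloxy)cyclobut-2-en-1-one (ring carbon epimers) | CC(C)=CCC/C(C)=C/Cc1cc([C@@H]2CC(=O)C=C(C3C(=O)C=C3O[Si](C(C)C)(C(C)C)C(C)C)O2)c(OCOC)cc1OCOC | intermediate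
26 | (2S)-2-Ar-6-[(1E)-4-oxo-2-(triisopropylsilyloxy)buta-1,3-dien-1-yl]-2,3-dihydro-4H-pyran-4-one (dienylketene) | CC(C)=CCC/C(C)=C/Cc1cc([C@@H]2CC(=O)C=C(/C=C(O[Si](C(C)C)(C(C)C)C(C)C)\C=C=O)O2)c(OCOC)cc1OCOC | intermediate
27 | (2S)-2-Ar-7-(triisopropylsilyloxy)-2,3-dihydro-4aH-chromene-4,5-dione (keto tautomer of ring A, C4a epimers) | CC(C)=CCC/C(C)=C/Cc1cc([C@@H]2CC(=O)C3C(=O)C=C(O[Si](C(C)C)(C(C)C)C(C)C)C=C3O2)c(OCOC)cc1OCOC | intermediate
28 | (2S)-2-Ar-5-hydroxy-7-(triisopropylsilyloxy)-2,3-dihydro-4H-chromen-4-one | CC(C)=CCC/C(C)=C/Cc1cc([C@@H]2CC(=O)c3c(O)cc(O[Si](C(C)C)(C(C)C)C(C)C)cc3O2)c(OCOC)cc1OCOC | intermediate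
29 | (2S)-2-[5-geranyl-2,4-bis(trimethylsilyloxy)phenyl]-7-(triisopropylsilyloxy)-5-(trimethylsilyloxy)-2,3-dihydro-4H-chromen-4-one | CC(C)=CCC/C(C)=C/Cc1cc([C@@H]2CC(=O)c3c(O[Si](C)(C)C)cc(O[Si](C(C)C)(C(C)C)C(C)C)cc3O2)c(O[Si](C)(C)C)cc1O[Si](C)(C)C | intermediate
30 | (2S)-2-(5-geranyl-2,4-dihydroxyphenyl)-5-hydroxy-7-(triisopropylsilyloxy)-2,3-dihydro-4H-chromen-4-one | CC(C)=CCC/C(C)=C/Cc1cc([C@@H]2CC(=O)c3c(O)cc(O[Si](C(C)C)(C(C)C)C(C)C)cc3O2)c(O)cc1O | intermediate
31 | kuwanon E, (2S)-2-{5-[(2E)-3,7-dimethylocta-2,6-dien-1-yl]-2,4-dihydroxyphenyl}-5,7-dihydroxy-2,3-dihydro-4H-chromen-4-one | CC(C)=CCC/C(C)=C/Cc1cc([C@@H]2CC(=O)c3c(O)cc(O)cc3O2)c(O)cc1O | target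

**Step count**

Total: 14 steps. Longest linear sequence: 13 steps (steps 1–10 and 12–14, from 4,6-dibromoresorcinol); step 11 is a one-step side branch.

**Steps most likely to fail, with fallbacks**

Step 12. The light may drive [2+2] photocycloaddition of the enone C=C to the ynol ether, or the ketene may be lost by dimerisation before the ynol ether captures it, so that the electrocyclic cascade never starts. The fallback uses known chemistry, takes ring A ready-made and sets C2 by catalysis; it sets out from bromide 5 and comes back to the route at 28. Bromine–lithium exchange of 5 (n-BuLi, THF, −78 °C), B(OMe)3 and mild aqueous hydrolysis would give [5-geranyl-2,4-bis(methoxymethoxy)phenyl]boronic acid F1. Commercial 5,7-dihydroxychromone would be silylated at its non-chelated 7-hydroxyl (i-Pr3SiCl, imidazole, DMF) to 5-hydroxy-7-(triisopropylsilyloxy)chromone F2. Asymmetric conjugate addition of F1 to F2, catalysed by Pd(OCOCF3)2 (divalent palladium) with the enantiomer of the tert-butyl pyridine–oxazoline ligand that leads to 2S (NH4PF6, H2O, ClCH2CH2Cl, 40–60 °C), would give 28 directly; the ligand sense would be fixed on a model chromone first.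

Step 10. Diazomethane may add as a 1,3-dipole across the electron-poor C5=C6 bond, or attack the carbonate carbonyl of the anhydride and return a methyl ester. The fallback delivers the diazo group by diazo transfer to a methyl ketone; it sets out from acid 17 and comes back at 19. Coupling of 17 with ethanethiol (EDC·HCl, DMAP, CH2Cl2) would give S-ethyl (2S)-2-Ar-4-oxo-3,4-dihydro-2H-pyran-6-carbothioate F3. Fukuyama coupling with methylzinc iodide (MeZnI, PdCl2(PPh3)2, toluene, rt) would give (2S)-6-acetyl-2-Ar-2,3-dihydro-4H-pyran-4-one F4. Kinetic enolisation of the acetyl group (LiN(SiMe3)2, THF, −78 °C) and acylation with CF3CO2CH2CF3 would give (2S)-2-Ar-6-(4,4,4-trifluoro-3-oxobutanoyl)-2,3-dihydro-4H-pyran-4-one F5, and detrifluoroacetylative diazo transfer (MeSO2N3, Et3N, H2O, MeCN) would give 19. The one equivalent of amide base at −78 °C is the only base exposure, and it is aimed at the more acidic acetyl protons.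

Step 8. The acid used for dehydration may ionise the benzylic C–O bond, which is activated by two ring oxygens, before or after ring closure; this would erode the C2 configuration or lead to elimination to a styryl ketone, and a MOM acetal may be cleaved as well. The fallback closes ring C by activation and base-mediated E1cB elimination in place of acid catalysis; it sets out from 14 and comes back at 16. Buffered desilylation (Bu4NF, AcOH, THF, 0 °C) would give lactol 15, which would be isolated. Acetylation of its anomeric hydroxyl (Ac2O, Et3N, DMAP, CH2Cl2, 0 °C) would give allyl (6S)-2-acetoxy-6-Ar-4-oxotetrahydro-2H-pyran-2-carboxylate F6, from which the amine removes a C3 proton and acetate leaves to give 16 without any Brønsted acid.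

**Further compounds**

F1 | step 12 | [5-geranyl-2,4-bis(methoxymethoxy)phenyl]boronic acid | CC(C)=CCC/C(C)=C/Cc1cc(B(O)O)c(OCOC)cc1OCOC
F2 | step 12 | 5-hydroxy-7-(triisopropylsilyloxy)-4H-chromen-4-one | O=c1ccoc2cc(O[Si](C(C)C)(C(C)C)C(C)C)cc(O)c12
F3 | step 10 | S-ethyl (2S)-2-Ar-4-oxo-3,4-dihydro-2H-pyran-6-carbothioate | CC(C)=CCC/C(C)=C/Cc1cc([C@@H]2CC(=O)C=C(C(=O)SCC)O2)c(OCOC)cc1OCOC
F4 | step 10 | (2S)-6-acetyl-2-Ar-2,3-dihydro-4H-pyran-4-one | CC(C)=CCC/C(C)=C/Cc1cc([C@@H]2CC(=O)C=C(C(C)=O)O2)c(OCOC)cc1OCOC
F5 | step 10 | (2S)-2-Ar-6-(4,4,4-trifluoro-3-oxobutanoyl)-2,3-dihydro-4H-pyran-4-one | CC(C)=CCC/C(C)=C/Cc1cc([C@@H]2CC(=O)C=C(C(=O)CC(=O)C(F)(F)F)O2)c(OCOC)cc1OCOC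
F6 | step 8 | allyl (6S)-2-acetoxy-6-Ar-4-oxotetrahydro-2H-pyran-2-carboxylate | CC(C)=CCC/C(C)=C/Cc1cc([C@@H]2CC(=O)CC(OC(C)=O)(C(=O)OCC=C)O2)c(OCOC)cc1OCOC
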